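## Retrosynthetic overview

1. The target is reached by hydrogenolysis of three benzyl ethers, preceded by acetylation of the 3-hydroxyl of a tri-O-benzyl dihydroflavonol.
2. Ring C is cut at O1–C8a and C4–C4a, giving 3,5-bis(benzyloxy)-4-methoxybenzyne (ring A) and a β-hydroxy acetal lactone that already carries O1, C2, C3, C4, ring B and both stereocentres; one fluoride-triggered aryne annulation makes both bonds and unmasks the 3-hydroxyl.
3. Enabling feature: the oxygen on C5 of ring A sits next to the ring-fusion carbon C4a, so the C4a≡C8a aryne is polarised for O1 to add at C8a and the carbanion to appear at C4a; O1 and the C4 acyl carbon are 1,3-related on the side chain, so that carbanion closes the six-membered ring C on the carbonyl.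
4. The lactone partner comes in one step from an anti aldol of the chiral butane-2,3-diacetal (BDA) of glycolic acid with 4-(benzyloxy)benzaldehyde; the acetal is at once auxiliary, 3-O protection and acyl activation, and it leaves during the annulation.
5. The ortho-silylaryl triflate comes from a C2v-symmetric phenol made from methyl 3,5-dihydroxy-4-methoxybenzoate; rings A and B are bought intact and ring C is the only ring formed (step 8).

Key step: step 8

Assumption: the (5S,6S) BDA-glycolate lactone is taken as a purchasable reagent, and its lithium enolate is taken to react anti to the axial methoxy group on C5 through a chair transition state to give the anti aldol, as is usual for this reagent class.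

## Route

Step 1
Reactants: 1 methyl 3,5-dihydroxy-4-methoxybenzoate
Product: 2 methyl 3,5-bis(benzyloxy)-4-methoxybenzoate
Conditions: BnBr (2.4 equiv), K2CO3, DMF, 60 °C
Reagents that add atoms: benzyl bromide, BrCc1ccccc1
Why: Williamson ether synthesis on both phenols under carbonate, which leaves the methyl ester and methyl ether untouched.

Step 2
Reactants: 2 methyl 3,5-bis(benzyloxy)-4-methoxybenzoate
Product: 3 [3,5-bis(benzyloxy)-4-methoxyphenyl]methanol
Conditions: LiAlH4, THF, 0 °C; aqueous NaOH work-up
Reagents that add atoms: none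
Why: Hydride reduction of the ester to the benzylic alcohol, with benzyl and methyl ethers inert.

Step 3
Reactants: 3 [3,5-bis(benzyloxy)-4-methoxyphenyl]methanol
Product: 4 3,5-bis(benzyloxy)-4-methoxybenzaldehyde
Conditions: MnO2 (activated, excess), CH2Cl2, 25 °C
Reagents that add atoms: none
Why: Selective MnO2 oxidation of a benzylic alcohol, which stops at the aldehyde.

Step 4
Reactants: 4 3,5-bis(benzyloxy)-4-methoxybenzaldehyde
Product: 6 3,5-bis(benzyloxy)-4-methoxyphenol, via aryl formate 5 (not isolated)
Conditions: mCPBA, CH2Cl2, 0 to 25 °C; then K2CO3 (cat.), MeOH, 25 °C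
Reagents that add atoms: 3-chloroperoxybenzoic acid, O=C(OO)c1cccc(Cl)c1
Why: Baeyer–Villiger (Dakin-type) oxidation in which the electron-rich aryl group migrates to give formate 5, whose methanolysis should give the C2v-symmetric phenol.

Step 5
Reactants: 6 3,5-bis(benzyloxy)-4-methoxyphenol
Product: 7 3,5-bis(benzyloxy)-2-bromo-4-methoxyphenol
Conditions: NBS (1.0 equiv), CH2Cl2, −78 to −40 °C, dark
Reagents that add atoms: N-bromosuccinimide, O=C1CCC(=O)N1Br
Why: Electrophilic aromatic bromination ortho to the hydroxyl, where the para position is blocked by the methoxy group and the two ortho positions are identical by symmetry, so only one monobromide can form.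

Step 6
Reactants: 7 3,5-bis(benzyloxy)-2-bromo-4-methoxyphenol
Product: 10 3,5-bis(benzyloxy)-4-methoxy-2-(trimethylsilyl)phenyl trifluoromethanesulfonate, via aryl trimethylsilyl ether 8 (not isolated), via lithium 2-silylphenoxide 9 (not isolated)
Conditions: HMDS, THF, 65 °C, then evaporation; n-BuLi (1.1 equiv), THF, −78 °C; Tf2O, −78 to 0 °C
Reagents that add atoms: hexamethyldisilazane, C[Si](C)(C)N[Si](C)(C)C; trifluoromethanesulfonic anhydride, O=S(=O)(OS(=O)(=O)C(F)(F)F)C(F)(F)F
Why: O-silylation, bromine–lithium exchange, 1,3-retro-Brook O-to-C silyl shift and triflation of the resulting phenoxide, the standard sequence to ortho-silylaryl triflates, with exchange much faster than any benzylic deprotonation at −78 °C.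

Step 7
Reactants: 11 (5S,6S)-5,6-dimethoxy-5,6-dimethyl-1,4-dioxan-2-one; 12 4-(benzyloxy)benzaldehyde
Product: 14 (3R,5S,6S)-3-[(R)-[4-(benzyloxy)phenyl](hydroxy)methyl]-5,6-dimethoxy-5,6-dimethyl-1,4-dioxan-2-one, via lithium enolate 13 (not isolated)
Conditions: LiN(SiMe3)2 (1.05 equiv), THF, −78 °C; then 12; AcOH quench at −78 °C
Reagents that add atoms: none
Why: Lithium enolate aldol addition in which the aldehyde approaches C3 anti to the axial methoxy group on C5 (setting 3R, the future C3 of the target) and the ring-locked (E)-enolate reacts through a Zimmerman–Traxler chair to give the anti carbinol (R, the future C2).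

Step 8
Reactants: 10 3,5-bis(benzyloxy)-4-methoxy-2-(trimethylsilyl)phenyl trifluoromethanesulfonate; 14 (3R,5S,6S)-3-[(R)-[4-(benzyloxy)phenyl](hydroxy)methyl]-5,6-dimethoxy-5,6-dimethyl-1,4-dioxan-2-one
Product: 17 (2R,3R)-5,7-bis(benzyloxy)-2-[4-(benzyloxy)phenyl]-3-hydroxy-6-methoxy-2,3-dihydro-4H-chromen-4-one, via aryne 15 (not isolated), via ring-opened hemiketal 16 (not isolated)
Conditions: CsF (4 equiv), 18-crown-6, THF, 0 to 25 °C, 10 (1.3 equiv) added slowly; then TFA/H2O (9:1), CH2Cl2, 0 °C
Reagents that add atoms: none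
Why: Proposed new method: fluoride removes the trimethylsilyl group of 10 and triflate leaves to give aryne 15; the only free hydroxyl of 14 adds to the aryne carbon that becomes C8a, the aryl anion so formed at C4a attacks the lactone carbonyl (the future C4), the tetrahedral intermediate collapses with opening of the dioxanone to hemiketal 16, and aqueous acid strips the butane-2,3-dione residue to free the 3-hydroxyl. The closest known reaction type is the fluoride-induced annulation of arynes with salicylate esters to xanthones (and with 2-aminobenzoates to acridones), extended here from a phenol bearing an aryl ester to an aliphatic β-hydroxy lactone, whose acetal-activated carbonyl should trap the short-lived aryl anion at least as fast as a benzoate does. Ring C is closed by 6-exo-trig anionic acyl substitution at the lactone carbonyl, following the intermolecular O-arylation. No stereocentre is created: C2 and C3 are carried over from 14, because the carbinol C–O bond is not touched (the oxygen is arylated with retention) and the acyl transfer takes place at the carbonyl carbon, and the 2,3-trans arrangement obtained is also the thermodynamically preferred one. The step needs regioselectivity in the aryne addition, which the benzyloxy group on C5 secures by polarising the C4a≡C8a bond (nucleophile to the distal, unhindered C8a; carbanion next to the alkoxy group at C4a), and chemoselectivity between the two side-chain oxygens, which is secured because the α-oxygen is locked in the acetal lactone and can neither compete nor migrate as an acetate would. The main competitor, proton transfer to the aryl anion to give only the open aryl ether, should be held back by the aprotic medium and the six-membered intramolecular attack on an activated carbonyl.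

Step 9
Reactants: 17 (2R,3R)-5,7-bis(benzyloxy)-2-[4-(benzyloxy)phenyl]-3-hydroxy-6-methoxy-2,3-dihydro-4H-chromen-4-one
Product: 18 (2R,3R)-5,7-bis(benzyloxy)-2-[4-(benzyloxy)phenyl]-6-methoxy-4-oxo-3,4-dihydro-2H-chromen-3-yl acetate
Conditions: Ac2O, pyridine, DMAP (cat.), CH2Cl2, 0 °C
Reagents that add atoms: acetic anhydride, CC(=O)OC(C)=O
Why: DMAP-catalysed O-acylation of the only free hydroxyl under mild base, which should leave C2 and C3 unchanged.

Step 10
Reactants: 18 (2R,3R)-5,7-bis(benzyloxy)-2-[4-(benzyloxy)phenyl]-6-methoxy-4-oxo-3,4-dihydro-2H-chromen-3-yl acetate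
Product: 19 6-methoxyaromadendrin 3-O-acetate, (2R,3R)-5,7-dihydroxy-2-(4-hydroxyphenyl)-6-methoxy-4-oxo-3,4-dihydro-2H-chromen-3-yl acetate
Conditions: H2 (1 atm), Pd/C, EtOAc/MeOH, 25 °C, stopped at full debenzylation
Reagents that add atoms: none
Why: Catalytic hydrogenolysis of the three benzyl ethers under neutral conditions, which should spare the acetate, the methyl ether, the conjugated C4 carbonyl and both stereocentres.

## Compound list

1 | methyl 3,5-dihydroxy-4-methoxybenzoate | COC(=O)c1cc(O)c(OC)c(O)c1 | starting material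
2 | methyl 3,5-bis(benzyloxy)-4-methoxybenzoate | COC(=O)c1cc(OCc2ccccc2)c(OC)c(OCc2ccccc2)c1 | intermediate
3 | [3,5-bis(benzyloxy)-4-methoxyphenyl]methanol | OCc1cc(OCc2ccccc2)c(OC)c(OCc2ccccc2)c1 | intermediate
4 | 3,5-bis(benzyloxy)-4-methoxybenzaldehyde | O=Cc1cc(OCc2ccccc2)c(OC)c(OCc2ccccc2)c1 | intermediate
5 | 3,5-bis(benzyloxy)-4-methoxyphenyl formate | O=COc1cc(OCc2ccccc2)c(OC)c(OCc2ccccc2)c1 | intermediate
6 | 3,5-bis(benzyloxy)-4-methoxyphenol | Oc1cc(OCc2ccccc2)c(OC)c(OCc2ccccc2)c1 | intermediate
7 | 3,5-bis(benzyloxy)-2-bromo-4-methoxyphenol | Oc1cc(OCc2ccccc2)c(OC)c(OCc2ccccc2)c1Br | intermediate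
8 | [3,5-bis(benzyloxy)-2-bromo-4-methoxyphenoxy]trimethylsilane | C[Si](C)(C)Oc1cc(OCc2ccccc2)c(OC)c(OCc2ccccc2)c1Br | intermediate
9 | lithium 3,5-bis(benzyloxy)-4-methoxy-2-(trimethylsilyl)phenolate | [Li+].[O-]c1cc(OCc2ccccc2)c(OC)c(OCc2ccccc2)c1[Si](C)(C)C | intermediate
10 | 3,5-bis(benzyloxy)-4-methoxy-2-(trimethylsilyl)phenyl trifluoromethanesulfonate | C[Si](C)(C)c1c(OS(=O)(=O)C(F)(F)F)cc(OCc2ccccc2)c(OC)c1OCc1ccccc1 | intermediate
11 | (5S,6S)-5,6-dimethoxy-5,6-dimethyl-1,4-dioxan-2-one | O=C1CO[C@](C)(OC)[C@@](C)(OC)O1 | starting material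
12 | 4-(benzyloxy)benzaldehyde | O=Cc1ccc(OCc2ccccc2)cc1 | starting material
13 | lithium enolate of 11, lithium (5S,6S)-5,6-dimethoxy-5,6-dimethyl-5,6-dihydro-1,4-dioxin-2-olate | [Li+].[O-]C1=CO[C@](C)(OC)[C@@](C)(OC)O1 | intermediate
14 | (3R,5S,6S)-3-[(R)-[4-(benzyloxy)phenyl](hydroxy)methyl]-5,6-dimethoxy-5,6-dimethyl-1,4-dioxan-2-one | O=C1[C@@H]([C@H](O)c2ccc(OCc3ccccc3)cc2)O[C@](C)(OC)[C@@](C)(OC)O1 | intermediate
15 | 3,5-bis(benzyloxy)-4-methoxy-1,2-didehydrobenzene (aryne) | COC1=C(OCc2ccccc2)C#CC=C1OCc1ccccc1 | intermediate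
16 | (2R,3R)-5,7-bis(benzyloxy)-2-[4-(benzyloxy)phenyl]-3-[(3-hydroxy-2,3-dimethoxybutan-2-yl)oxy]-6-methoxy-2,3-dihydro-4H-chromen-4-one, acetal carbons configured as in 14 | COc1c(OCc2ccccc2)cc2c(c1OCc1ccccc1)C(=O)[C@H](O[C@](C)(OC)[C@@](C)(OC)O)[C@@H](c1ccc(OCc3ccccc3)cc1)O2 | intermediate
17 | (2R,3R)-5,7-bis(benzyloxy)-2-[4-(benzyloxy)phenyl]-3-hydroxy-6-methoxy-2,3-dihydro-4H-chromen-4-one | COc1c(OCc2ccccc2)cc2c(c1OCc1ccccc1)C(=O)[C@H](O)[C@@H](c1ccc(OCc3ccccc3)cc1)O2 | intermediate
18 | (2R,3R)-5,7-bis(benzyloxy)-2-[4-(benzyloxy)phenyl]-6-methoxy-4-oxo-3,4-dihydro-2H-chromen-3-yl acetate | COc1c(OCc2ccccc2)cc2c(c1OCc1ccccc1)C(=O)[C@H](OC(C)=O)[C@@H](c1ccc(OCc3ccccc3)cc1)O2 | intermediate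
19 | 6-methoxyaromadendrin 3-O-acetate, (2R,3R)-5,7-dihydroxy-2-(4-hydroxyphenyl)-6-methoxy-4-oxo-3,4-dihydro-2H-chromen-3-yl acetate | COc1c(O)cc2c(c1O)C(=O)[C@H](OC(C)=O)[C@@H](c1ccc(O)cc1)O2 | target

## Summary and risks

Total step count: 10. Longest linear sequence: 9 steps (steps 1 to 6, then 8, 9 and 10); step 7 is a one-step convergent branch.

**Steps most likely to fail**

1. Step 8 (proposed new method). Proton transfer to the C4a aryl anion may outrun its attack on the lactone carbonyl and give only the open aryl ether. Retro-aldol cleavage of 14 under fluoride, or slow addition of the neutral alcohol with loss of the aryne to self-reaction, are the other failure modes. The fallback uses known chemistry and closes ring C through O1–C2 instead; it sets out from 6 and comes back at 17. Phenol 6 is C-acetylated at a free ortho position (Ac2O, BF3·OEt2, Friedel–Crafts/Fries conditions) to 1-[2,4-bis(benzyloxy)-6-hydroxy-3-methoxyphenyl]ethan-1-one F1. The phenol is masked (MOMCl, NaH, DMF) as 1-[2,4-bis(benzyloxy)-3-methoxy-6-(methoxymethoxy)phenyl]ethan-1-one F2. Claisen–Schmidt condensation with 12 (KOH, EtOH) should give (E)-1-[2,4-bis(benzyloxy)-3-methoxy-6-(methoxymethoxy)phenyl]-3-[4-(benzyloxy)phenyl]prop-2-en-1-one F3. Juliá–Colonna epoxidation (poly-L-leucine, urea–H2O2, DBU, THF) should give [2,4-bis(benzyloxy)-3-methoxy-6-(methoxymethoxy)phenyl][(2R,3S)-3-[4-(benzyloxy)phenyl]oxiran-2-yl]methanone F4. HCl in MeOH/THF then removes the methoxymethyl group, and the freed phenol opens the epoxide at the benzylic carbon with inversion, which should give 17.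

2. Step 7. Facial or anti/syn selection may be insufficient with the electron-rich aromatic aldehyde, or the aldolate may undergo retro-aldol equilibration before the quench. The fallback replaces the aldol by acylation and catalyst-controlled reduction; it sets out from 11 and comes back at 14. The lithium enolate of 11 (2 equiv LiN(SiMe3)2, THF, −78 °C) is C-acylated with 4-(benzyloxy)benzoyl chloride to (3R,5S,6S)-3-[4-(benzyloxy)benzoyl]-5,6-dimethoxy-5,6-dimethyl-1,4-dioxan-2-one F5, whose C3 substituent settles in the equatorial position. Noyori asymmetric transfer hydrogenation (RuCl[(S,S)-TsDPEN](p-cymene), HCO2H/Et3N, 25 °C) then sets the carbinol under catalyst control; on the usual aryl-ketone model it should give the (R)-alcohol 14.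

3. Step 5. The very electron-rich para-methoxyphenol may be brominated twice or oxidised to a quinone instead of giving the monobromide. The fallback uses directed ortho-metalation instead of electrophilic halogenation; it sets out from 6 and comes back at 10, bypassing steps 5 and 6. Phenol 6 and isopropyl isocyanate (Et3N cat., CH2Cl2) give 3,5-bis(benzyloxy)-4-methoxyphenyl N-isopropylcarbamate F6. In situ N-silylation (TMSOTf, TMEDA), ortho-lithiation (n-BuLi, TMEDA, Et2O, −78 °C), TMSCl quench and mild acidic work-up should give 3,5-bis(benzyloxy)-4-methoxy-2-(trimethylsilyl)phenyl N-isopropylcarbamate F7. One-pot carbamate cleavage and triflation (Et2NH, DBU, MeCN, 40 °C; then PhNTf2) should give 10.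

Further compounds
F1 | step 8 | 1-[2,4-bis(benzyloxy)-6-hydroxy-3-methoxyphenyl]ethan-1-one | CC(=O)c1c(O)cc(OCc2ccccc2)c(OC)c1OCc1ccccc1
F2 | step 8 | 1-[2,4-bis(benzyloxy)-3-methoxy-6-(methoxymethoxy)phenyl]ethan-1-one | CC(=O)c1c(OCOC)cc(OCc2ccccc2)c(OC)c1OCc1ccccc1
F3 | step 8 | (E)-1-[2,4-bis(benzyloxy)-3-methoxy-6-(methoxymethoxy)phenyl]-3-[4-(benzyloxy)phenyl]prop-2-en-1-one | O=C(/C=C/c1ccc(OCc2ccccc2)cc1)c1c(OCOC)cc(OCc2ccccc2)c(OC)c1OCc1ccccc1
F4 | step 8 | [2,4-bis(benzyloxy)-3-methoxy-6-(methoxymethoxy)phenyl][(2R,3S)-3-[4-(benzyloxy)phenyl]oxiran-2-yl]methanone | O=C(c1c(OCOC)cc(OCc2ccccc2)c(OC)c1OCc1ccccc1)[C@@H]1O[C@H]1c1ccc(OCc2ccccc2)cc1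
F5 | step 7 | (3R,5S,6S)-3-[4-(benzyloxy)benzoyl]-5,6-dimethoxy-5,6-dimethyl-1,4-dioxan-2-one | O=C1[C@@H](C(=O)c2ccc(OCc3ccccc3)cc2)O[C@](C)(OC)[C@@](C)(OC)O1
F6 | step 5 | 3,5-bis(benzyloxy)-4-methoxyphenyl N-isopropylcarbamate | CC(C)NC(=O)Oc1cc(OCc2ccccc2)c(OC)c(OCc2ccccc2)c1
F7 | step 5 | 3,5-bis(benzyloxy)-4-methoxy-2-(trimethylsilyl)phenyl N-isopropylcarbamate | CC(C)NC(=O)Oc1cc(OCc2ccccc2)c(OC)c(OCc2ccccc2)c1[Si](C)(C)C
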